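## Retrosynthetic overview

1. Bought pieces: tryptophol (1; its acetate 2 carries indole ring A), indole (3; ring B) and (R)-glyceraldehyde acetonide (4; the only source of chirality).
2. First disconnection, C3 of ring B to the future methine carbon: 3 + 4 + p-toluenesulfinic acid give, through carbinol 5 and alkylideneindolenine 6, the bench-stable sulfone 7.
3. Key disconnection, C2 of ring A to the methine carbon: light-driven ionisation of 7 and capture of the resulting cation by 2 gives 8; the dioxolane centre from 4 steers the new methine centre.
4. Last step: hydrolysis of the acetal in 8 gives Colletotryptin C (9).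
5. Ring order: no ring is built; both indoles and the dioxolane are bought, and the dioxolane is opened last.

Assumption: aldehyde 4 is bought as its stabilised solution and used fresh; the target is the (1S,2S) isomer encoded by the given SMILES.

## Route

Step 1
Reactants: 1 tryptophol [2-(1H-indol-3-yl)ethanol]
Product: 2 tryptophol acetate [2-(1H-indol-3-yl)ethyl acetate]
Conditions: Ac2O (1.2 equiv), pyridine, 0 °C → rt
Reagents that add atoms: acetic anhydride, CC(=O)OC(C)=O
Why: Chemoselective O-acetylation of the primary alcohol, since the indole N–H is not acylated by Ac2O/pyridine without a strong base; no stereocentre is involved.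

Step 2
Reactants: 3 indole; 4 (R)-2,2-dimethyl-1,3-dioxolane-4-carbaldehyde
Product: 7 3-{[(4R)-2,2-dimethyl-1,3-dioxolan-4-yl](4-methylbenzenesulfonyl)methyl}-1H-indole (both epimers at the sulfonyl carbon), via carbinol 5 (not isolated), via alkylideneindolenine 6 (not isolated)
Conditions: TolSO2H (1.3 equiv), TsOH (10 mol %), 4 Å MS, EtOAc, 0 °C → rt
Reagents that add atoms: p-toluenesulfinic acid, Cc1ccc(cc1)S(=O)O
Why: Three-component sulfonyl-indole synthesis (Friedel–Crafts hydroxyalkylation to 5, acid ionisation to N-protonated 6, then sulfinate addition, which outruns a second indole); the bought dioxolane centre is untouched and the new sulfonyl-bearing centre needs no control because step 3 erases it.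

Step 3
Reactants: 7 3-{[(4R)-2,2-dimethyl-1,3-dioxolan-4-yl](4-methylbenzenesulfonyl)methyl}-1H-indole; 2 tryptophol acetate (3 equiv)
Product: 8 2-{2-[(S)-[(4S)-2,2-dimethyl-1,3-dioxolan-4-yl](1H-indol-3-yl)methyl]-1H-indol-3-yl}ethyl acetate
Conditions: 3,6-di-tert-butyl-9-mesityl-10-phenylacridinium tetrafluoroborate (2 mol %), CH2Cl2–HFIP 4:1, 450 nm LEDs, −20 °C, Ar; cold aq. NaHCO3
Reagents that add atoms: none
Why: Proposed new method: a redox-neutral photochemical SN1 (desulfinative Friedel–Crafts) in which the excited acridinium oxidises the indole ring of 7, the radical cation loses a tosyl radical by mesolytic β-C–S cleavage and so returns the sulfone to the N-protonated form of 6 first met in step 2, the acridine radical hands the electron back to the tosyl radical (sulfinate, then TolSO2H with the proton freed on rearomatisation), and C2 of 2 adds to the exocyclic carbon of that cation at −20 °C, where 7 does not ionise in the dark and sulfinate return only regenerates 7; the methine centre is set by the bought dioxolane centre, whose C–H eclipses the exocyclic C=C (allylic 1,3-strain against indole C2–H) so that ring A enters anti to the C4–C5 bond on the face of the ring oxygen (Cornforth-type transition state), predicted to give the (S) centre (estimated d.r. about 4:1, epimer removed by chromatography); the closest known reaction types are mesolytic carbocation generation from photo-oxidised alkoxyamines or benzylic thioethers and the Lewis-acid Friedel–Crafts substitution of 3-(1-arylsulfonylalkyl)indoles.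

Step 4
Reactants: 8 2-{2-[(S)-[(4S)-2,2-dimethyl-1,3-dioxolan-4-yl](1H-indol-3-yl)methyl]-1H-indol-3-yl}ethyl acetate
Product: 9 Colletotryptin C, 2-{2-[(1S,2S)-2,3-dihydroxy-1-(1H-indol-3-yl)propyl]-1H-indol-3-yl}ethyl acetate
Conditions: AcOH–H2O 4:1, 40 °C
Reagents that add atoms: none
Why: Acid-catalysed hydrolysis of the terminal isopropylidene acetal (acetal deprotection) in aqueous acetic acid, which is too weak to ionise the bis(indolyl)methine or cleave the primary acetate, so both stereocentres pass through unchanged.

## Compound list

1 | tryptophol, 2-(1H-indol-3-yl)ethanol | OCCc1c[nH]c2ccccc12 | starting material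
2 | tryptophol acetate, 2-(1H-indol-3-yl)ethyl acetate | CC(=O)OCCc1c[nH]c2ccccc12 | intermediate
3 | indole | c1ccc2[nH]ccc2c1 | starting material
4 | (R)-2,2-dimethyl-1,3-dioxolane-4-carbaldehyde, (R)-glyceraldehyde acetonide | O=C[C@H]1COC(C)(C)O1 | starting material
5 | [(4R)-2,2-dimethyl-1,3-dioxolan-4-yl](1H-indol-3-yl)methanol, both carbinol epimers | OC(c1c[nH]c2ccccc12)[C@H]1COC(C)(C)O1 | intermediate (not isolated)
6 | 3-{[(4S)-2,2-dimethyl-1,3-dioxolan-4-yl]methylidene}-3H-indole, reacting as its N-protonated form | N1=CC(=C[C@H]2COC(C)(C)O2)c2ccccc12 | intermediate (not isolated)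
7 | 3-{[(4R)-2,2-dimethyl-1,3-dioxolan-4-yl](4-methylbenzenesulfonyl)methyl}-1H-indole, both epimers at the sulfonyl carbon | Cc1ccc(cc1)S(=O)(=O)C(c1c[nH]c2ccccc12)[C@H]1COC(C)(C)O1 | intermediate
8 | 2-{2-[(S)-[(4S)-2,2-dimethyl-1,3-dioxolan-4-yl](1H-indol-3-yl)methyl]-1H-indol-3-yl}ethyl acetate | CC(=O)OCCc1c([C@H](c2c[nH]c3ccccc23)[C@H]2COC(C)(C)O2)[nH]c2ccccc12 | intermediate
9 | Colletotryptin C, 2-{2-[(1S,2S)-2,3-dihydroxy-1-(1H-indol-3-yl)propyl]-1H-indol-3-yl}ethyl acetate | CC(=O)OCCc1c([C@H](c2c[nH]c3ccccc23)[C@H](O)CO)[nH]c2ccccc12 | target

## Step count and risks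

Total steps: 4. Longest linear sequence: 3 (3/4 → 7 → 8 → 9, or 1 → 2 → 8 → 9).

**Step 3 (most likely to fail).** The photochemical ionisation is new, and both the sense and the level of 1,2-induction are predicted from a model, not from precedent. The excess of 2 may also quench the excited catalyst unproductively. The fallback sets out from 7 and 2 and comes back to the route at 8. Sulfone 7 and 2 (3 equiv) are treated with Sc(OTf)3 (10 mol %) in CH2Cl2 at −40 → −20 °C. This is the established Lewis-acid Friedel–Crafts substitution of arenesulfonyl indoles, joined to the well-known acid-mediated C2-alkylation of 3-substituted indoles by 3-indolylmethyl cations. It passes through the same N-protonated 6, so the same stereochemical model applies. No new compound arises on this path (entry F0).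

**Step 2.** The acid-labile, easily hydrated aldehyde 4 may lose its acetal or give the symmetrical bis(indolyl)methane. The fallback sets out from 3 and 4 and comes back at 7. Indole is deprotonated with EtMgBr in Et2O–toluene at 0 °C to give indol-1-ylmagnesium bromide F1. This adds through C3 to 4 at −78 °C; after a pH 7 buffer quench the crude carbinol 5 is obtained. Carbinol 5 is treated at once with TolSO2H (1.2 equiv) in CH2Cl2 at 0 °C to give 7.

**Step 4.** The acid may erode the acetate or the bis(indolyl)methine. The fallback sets out from 7 and comes back at 9, with the acetal removed before the sensitive C–C bond exists. The acid-tolerant sulfone 7 is hydrolysed in AcOH–H2O 4:1 at 40 °C to (2R)-3-(1H-indol-3-yl)-3-(4-methylbenzenesulfonyl)propane-1,2-diol F2. F2 is then coupled with 2 under the step 3 conditions (or the Sc(OTf)3 conditions above). It ionises to the N-protonated form of (2S)-3-(3H-indol-3-ylidene)propane-1,2-diol F3, which is not isolated and is captured by 2 to give 9 directly; the free diol may change the diastereomer ratio.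

## Further compounds

F1 | step 2 | indol-1-ylmagnesium bromide | Br[Mg]n1ccc2ccccc12
F0 | step 3 | none | none
F2 | step 4 | (2R)-3-(1H-indol-3-yl)-3-(4-methylbenzenesulfonyl)propane-1,2-diol, both epimers at the sulfonyl carbon | Cc1ccc(cc1)S(=O)(=O)C(c1c[nH]c2ccccc12)[C@H](O)CO
F3 | step 4 | (2S)-3-(3H-indol-3-ylidene)propane-1,2-diol, reacting as its N-protonated form | N1=CC(=C[C@H](O)CO)c2ccccc12
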